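Time separates elm from larch: the same charge is read at 40 h and at 20 h, so we follow the excess of product along a single curve.

| setting | north-west | north | south-east | elm | larch |
|---|---|---|---|---|---|
| left-handed substrate | 0.27 M | 1.1 M | 0.53 M | 0.53 M | 0.53 M |
| right-handed substrate | 0.27 M | 1.1 M | 0.53 M | 0.53 M | 0.53 M |
| gas | 60 mM (held) | 60 mM (held) | 60 mM (held) | 60 mM (held) | 60 mM (held) |
| precatalyst | 2 mol% | 2 mol% | 3 mol% | 2 mol% | 2 mol% |
| remark | run made earlier | run made earlier | run made earlier |  |  |
| time |  |  |  | 40 h | 20 h |

| run | time / h | left-handed product / % | right-handed product / % |
|---|---|---|---|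
| north-west | 8.00 | 2.4 | 1.8 |
| north-west | 15.0 | 9.5 | 3.6 |
| north-west | 25.0 | 19.5 | 12.6 |
| north-west | 30.0 | 25.5 | 15.7 |
| north-west | 40.0 | 35.3 | 23.0 |
| north | 4.00 | 1.2 | 0.6 |
| north | 10.0 | 3.8 | 3.1 |
| north | 20.0 | 13.4 | 7.0 |
| north | 30.0 | 20.0 | 11.5 |
| north | 40.0 | 27.4 | 17.1 |
| south-east | 8.00 | 4.8 | 1.6 |
| south-east | 15.0 | 13.0 | 6.8 |
| south-east | 25.0 | 25.1 | 15.5 |
| south-east | 30.0 | 30.1 | 19.0 |
| south-east | 40.0 | 39.0 | 27.8 |

(standard deviation of a reading: 0.5 percentage points)

- the flask that ends with the higher excess of left-handed product over right-handed product in the product, or "neither" when 2 percentage points or less lies between them (elm / larch / neither)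
- excess of left-handed product over right-handed product in the product at the end, elm
- excess of left-handed product over right-handed product in the product at the end, larch

- free catalyst is single-handed; left-handed substrate and right-handed substrate are mirror images of each other, charged as a racemate, each of them at the stated concentration
- at the start none of the gas is in solution
- an excess is below zero if the other one leads

1. A product percentage counts both substrates together. With P and Q the left-handed and right-handed product percentages, the remaining fractions of the two substrates are therefore 1 − 2P and 1 − 2Q. We call x = −ln(1 − 2P) the exposure of the left-handed substrate.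

2. We assume each substrate falls in proportion to its own amount under the same catalyst and gas, so the ratio of the two logarithms should hold constant. The first readings stand too near the scatter of 0.5 percentage points, so we use the last: 1.99 in the north-west run, 1.90 in the north run, 1.86 in the south-east run. Their mean is s = 1.92, our selectivity factor, the logarithm of the remaining left-handed fraction over that of the right-handed.

3. We scale the south-east run down by its loading, from 3 mol% to 2 mol%. For elm this gives x = 1.01. That run has no reading at 20 h, so for larch we replace the curve by the mean of its readings at 15.0 h and 25.0 h, which gives x = 0.333.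

4. The right-handed exposure is x/s, and the excess is (P − Q)/(P + Q). We reckon 21.6% for elm and 27.9% for larch.

5. The weak link is the scaling by loading, so we reforge it from other runs. The north-west and north runs have elm's loading and bracket its substrate concentration. Their last exposures, 1.22 and 0.794, average 1.01. At fixed s the excess falls as x rises, so the lower exposure is the harder test for larch: it gives elm 23.5%, which is lower than our larch figure by 4.4 points, more than the margin. We commit to larch.

The forecast names larch, with 22% for elm and 28% for larch, and says “Larch, stopped earlier, ends higher”.

The simulation gives 19.9% for elm and 27.6% for larch, so larch ends higher.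

    partner + free catalyst + left-handed substrate → free catalyst + left-handed product (k = 1100 M⁻² h⁻¹)
    partner + free catalyst + right-handed substrate → free catalyst + right-handed product (k = 570 M⁻² h⁻¹)
    partner + precatalyst → free catalyst + spent reagent (k = 0.150 M⁻¹ h⁻¹)
    2 free catalyst → spent catalyst (k = 1.90 M⁻¹ h⁻¹)
    gas ⇌ partner, rate k5*(csat - [partner]) (kL = 0.580 h⁻¹)

In larch, partner is used 1.8 times as fast for the left-handed product as for the right-handed at 11.3 h, and 1.6 times at 20.0 h, where s times the substrate ratio, 33.8% to 40.8%, gives 1.59. The larch mixture read at 3.0 d keeps 1.4% of its left-handed substrate, from which s gives 10.9% of the right-handed, against 11% found, and its excess stands at 5.16%.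

The numbers in the tables stem from a simulated flask with made-up constants; noise was put on by code.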